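The key step exploits the unbranched, heteroatom-free methylene chain C3'–C23' (C1' = benzylic CH2, C2' = ketone). It is cut at C10'–C11', between two plain CH2 groups, because two feedstock acids meet there: C11'–C23' is myristic acid minus CO2, and C2'–C10' is sebacic acid minus CO2, its other carboxyl having become the ketone. One mixed Kolbe electrolysis expels both CO2 and joins the two primary radicals, with no metal reagent or activating group. The precursor is 11-(3,5-diacetoxyphenyl)-10-oxoundecanoic acid. The resorcinol ring is carried as its electron-poor diacetate so that the anode oxidises carboxylate, not arene. Methanolysis then frees the target.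

Key step: step 3

Remark: the target has no stereocentre and no stereogenic double bond. It is achiral, so no step has to control configuration.

Step 1
Reactants: 1 3,5-dihydroxybenzyl alcohol
Product: 2 3,5-diacetoxybenzyl bromide (5-(bromomethyl)benzene-1,3-diyl diacetate)
Conditions: AcBr (4 equiv), AcOH–CH2Cl2, 0 °C to rt
Reagents that add atoms: acetyl bromide, CC(=O)Br
Why: Acetyl bromide O-acetylates both phenols and the benzylic alcohol, and the HBr set free then replaces the benzylic oxygen by SN2 substitution (one-pot acylation/bromination known for hydroxybenzyl alcohols), while the meta oxygen substituents give no support to a benzylic cation and so hold back Friedel–Crafts self-alkylation.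

Step 2
Reactants: 2 3,5-diacetoxybenzyl bromide; 3 sebacoyl chloride (decanedioyl dichloride)
Product: 6 11-(3,5-diacetoxyphenyl)-10-oxoundecanoic acid, via 3,5-diacetoxybenzylzinc bromide 4 (not isolated), via keto acid chloride 5 (not isolated)
Conditions: (i) activated Zn dust, LiCl, THF, 0 °C; (ii) slow addition to 3 (4 equiv), Pd(PPh3)4 (2 mol %), toluene–THF, 0 °C; (iii) H2O–THF, 0 °C to rt. The sebacic acid formed from surplus 3 is filtered off from CH2Cl2.
Reagents that add atoms: water, O
Why: LiCl-assisted zinc insertion into the benzylic C–Br bond gives a soft organozinc that leaves aryl acetates alone, the Pd-catalysed Negishi acylation stops at the ketone, slow inverse addition to a fourfold excess of the symmetrical diacid chloride keeps double acylation small, and the water quench turns the second COCl directly into the free acid so that no saponification endangers the acetates.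

Step 3
Reactants: 6 11-(3,5-diacetoxyphenyl)-10-oxoundecanoic acid; 7 myristic acid (tetradecanoic acid)
Product: 8 5-(2-oxotricosyl)benzene-1,3-diyl diacetate
Conditions: 7 (5 equiv, premixed with Me4NOH·5H2O, about 0.3 equiv per CO2H), then 6, acetone, undivided cell, two glassy-carbon plates, constant current with rapid alternating polarity (square wave, about 50 ms per half-cycle), 35–40 °C, until 6 is consumed
Reagents that add atoms: none
Why: Each carboxylate is oxidised by one electron at the electrode that is momentarily the anode, both acyloxy radicals lose CO2 at once, and the tridecyl radical from 7 combines with the primary omega-radical from 6 in the radical-rich layer at the surface to form the C10'–C11' bond, while carboxyl protons are reduced to H2 at the other electrode. The closest known reaction type is the mixed (hetero) Kolbe electrolysis, long used to splice fatty acids onto half-esters and remote keto acids, here in its alternating-polarity variant on carbon in acetone, in which every cathodic half-cycle re-forms carboxylate at the surface that oxidises it next and levels the local pH, which spares the base-labile aryl acetates. No ring is closed and no stereocentre is formed. Radical-versus-cation selectivity rests on the substrate, since both radical carbons are primary and flanked only by CH2 groups (the C2' ketone lies eight methylenes away), so that over-oxidation to Hofer–Moest products should stay minor. Chemoselectivity at the anode rests on the two acetoxy groups, which lift the oxidation potential of the ring into the range of simple alkylbenzenes that survive Kolbe conditions, whereas the free resorcinol or its ethers would be oxidised before the carboxylate, and the weakly basic carboxylate buffer does not enolise the C1' methylene. Cross- versus homo-coupling is only statistical, so cheap 7 is used in fivefold excess to pair most radicals from 6 with tridecyl radicals, and the apolar hydrocarbon homodimer and the far more polar diketone homodimer should part from 8 on filtration and chromatography.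

Step 4
Reactants: 8 5-(2-oxotricosyl)benzene-1,3-diyl diacetate
Product: 9 5-(2'-oxotricosyl)resorcinol
Conditions: conc. HCl (cat.), MeOH–THF (3:1), 50 °C, N2; aqueous work-up
Reagents that add atoms: none
Why: Acid-catalysed transesterification (methanolysis) of the two activated aryl esters frees the phenols, the ketone can at most form a dimethyl ketal that the aqueous work-up returns, and the meta placement of the side chain relative to both OH groups leaves no cyclisation path.

Compound list
1 | 3,5-dihydroxybenzyl alcohol | OCc1cc(O)cc(O)c1 | starting material
2 | 3,5-diacetoxybenzyl bromide | BrCc1cc(OC(C)=O)cc(OC(C)=O)c1 | intermediate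
3 | sebacoyl chloride (decanedioyl dichloride) | O=C(Cl)CCCCCCCCC(=O)Cl | starting material
4 | 3,5-diacetoxybenzylzinc bromide | Br[Zn]Cc1cc(OC(C)=O)cc(OC(C)=O)c1 | intermediate
5 | 11-(3,5-diacetoxyphenyl)-10-oxoundecanoyl chloride | O=C(Cl)CCCCCCCCC(=O)Cc1cc(OC(C)=O)cc(OC(C)=O)c1 | intermediate
6 | 11-(3,5-diacetoxyphenyl)-10-oxoundecanoic acid | OC(=O)CCCCCCCCC(=O)Cc1cc(OC(C)=O)cc(OC(C)=O)c1 | intermediate
7 | myristic acid (tetradecanoic acid) | CCCCCCCCCCCCCC(=O)O | starting material
8 | 5-(2-oxotricosyl)benzene-1,3-diyl diacetate | CCCCCCCCCCCCCCCCCCCCCC(=O)Cc1cc(OC(C)=O)cc(OC(C)=O)c1 | intermediate
9 | 5-(2'-oxotricosyl)resorcinol | CCCCCCCCCCCCCCCCCCCCCC(=O)Cc1cc(O)cc(O)c1 | target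

Total step count: 4. Longest linear sequence: 4 (1 → 2 → 6 → 8 → 9).

Steps most likely to fail

1. Step 3 (key step). Several things may go wrong:
- The charge may be spent on pairing of like radicals, on over-oxidation of the radicals to cations, or on hydrogen abstraction from the solvent.
- Waxy hydrocarbon may coat the electrodes.
- Partial loss of an acetate would expose a phenol to anodic oxidation and film formation.

The fallback sets out from 6 and 7 and comes back at 8. It makes the same bond at a cathode under nickel control instead of at an anode. Acids 6 and 7 are each condensed with N-hydroxyphthalimide (DIC, cat. DMAP, CH2Cl2) to give the N-hydroxyphthalimide ester of 6 F1 and the N-hydroxyphthalimide ester of myristic acid F2. F1 and an excess of F2 are then submitted to the nickel-electrocatalytic doubly decarboxylative alkyl–alkyl coupling (NiCl2·6H2O, terpyridine-type ligand, AgNO3, Mg sacrificial anode, carbon cathode, NMP, rt). This never exposes the arene to an oxidising potential and should give 8.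

2. Step 2. Several things may go wrong:
- Wurtz-type homocoupling may compete during the zinc insertion.
- A second acylation may occur at the far acyl end.
- Zinc salts may promote opening of THF by the surplus acid chloride.
- Removal of the large amount of diacid may be tedious.

The fallback sets out from 2 (through its zinc reagent 4) and comes back at 6. It replaces the statistical differentiation of the two acyl ends by a protecting group. Commercial 10-(tert-butoxy)-10-oxodecanoic acid F3 is converted under neutral conditions (1-chloro-N,N,2-trimethylprop-1-en-1-amine, CH2Cl2, 0 °C) into tert-butyl 10-chloro-10-oxodecanoate F4. One equivalent of F4 is coupled with 4 under the same palladium catalysis to give tert-butyl 11-(3,5-diacetoxyphenyl)-10-oxoundecanoate F5. TFA–CH2Cl2 then removes the tert-butyl group without touching the aryl acetates and gives 6.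

3. Step 1. Substitution at the benzylic position may stall at the ester stage, and acid-promoted Friedel–Crafts oligomerisation may set in before both phenols are acylated. The fallback sets out from 1 and comes back at 2. It separates the two events and makes the C–Br bond under neutral conditions. Appel bromination of 1 (CBr4, PPh3, THF, 0 °C) gives 3,5-dihydroxybenzyl bromide F6. The phenols are then acetylated without any amine that could quaternise the bromide (Ac2O, cat. H2SO4, 0 °C), which gives 2.

Further compounds
F1 | step 3 | N-hydroxyphthalimide ester of 6 (1,3-dioxoisoindolin-2-yl 11-(3,5-diacetoxyphenyl)-10-oxoundecanoate) | O=C(CCCCCCCCC(=O)Cc1cc(OC(C)=O)cc(OC(C)=O)c1)ON1C(=O)c2ccccc2C1=O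
F2 | step 3 | N-hydroxyphthalimide ester of myristic acid (1,3-dioxoisoindolin-2-yl tetradecanoate) | CCCCCCCCCCCCCC(=O)ON1C(=O)c2ccccc2C1=O
F3 | step 2 | 10-(tert-butoxy)-10-oxodecanoic acid (bought) | CC(C)(C)OC(=O)CCCCCCCCC(=O)O
F4 | step 2 | tert-butyl 10-chloro-10-oxodecanoate | CC(C)(C)OC(=O)CCCCCCCCC(=O)Cl
F5 | step 2 | tert-butyl 11-(3,5-diacetoxyphenyl)-10-oxoundecanoate | CC(C)(C)OC(=O)CCCCCCCCC(=O)Cc1cc(OC(C)=O)cc(OC(C)=O)c1
F6 | step 1 | 3,5-dihydroxybenzyl bromide | Oc1cc(O)cc(CBr)c1
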